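Chain atoms are numbered from the benzylic carbon C1; the only ring, the dimethoxybenzene, is a spectator and no ring is formed. The key step exploits the acyclic segment C2–C3–C4–C5: the C3 carbinol carbon lies between two methylenes, and C5 can be held as a methylidene-bearing sp2 carbon until late. Cutting C2–C3 and C4–C5 leaves a vinyl unit (C3–C4). A palladium-catalysed conjunctive coupling of an arylethyl boronate, vinyllithium and hept-1-en-2-yl triflate forges both bonds at once and sets C3 as an (S)-configured C–B bond. The precursor is the lithium ate complex of the arylethyl pinacol boronate with vinyllithium. Boron oxidation, alkene cleavage and a hydroxyl-directed Tishchenko reduction complete the anti-diol monoacetate.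

Key step: step 4

Assumption: the (Sp,Sp) series of the MandyPhos ligand is taken as the antipode that leads to the (3S)-boronate; the sense is to be confirmed on the first run (Mosher ester analysis of alcohol 11), and the (Rp,Rp) antipode is used with nothing else changed if it proves opposite.

Step 1
Reactants: 1 3,4-dimethoxystyrene; 2 pinacolborane
Product: 3 2-[2-(3,4-dimethoxyphenyl)ethyl]-4,4,5,5-tetramethyl-1,3,2-dioxaborolane
Conditions: 2 (1.2 equiv), [Ir(cod)Cl]2 (1.5 mol%), 1,2-bis(diphenylphosphino)ethane (3 mol%), CH2Cl2, rt
Reagents that add atoms: none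
Why: Iridium-catalysed hydroboration of a vinylarene, in which the chelating bisphosphine should steer boron to the terminal carbon (anti-Markovnikov) and so avoid the benzylic boronate; no stereocentre is formed.

Step 2
Reactants: 4 heptan-2-one
Product: 6 hept-1-en-2-yl trifluoromethanesulfonate, via lithium hept-1-en-2-olate 5 (not isolated)
Conditions: 4 added to LiN(iPr)2 (1.1 equiv), THF, −78 °C; then PhNTf2 (1.05 equiv), −78 → 0 °C
Reagents that add atoms: N-phenylbis(trifluoromethanesulfonimide), O=S(=O)(N(c1ccccc1)S(=O)(=O)C(F)(F)F)C(F)(F)F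
Why: Kinetic deprotonation of the methyl ketone by the hindered amide (ketone added to excess base at low temperature) should give the less substituted enolate, which is O-sulfonylated by the triflimide (enol triflate synthesis); a 1,1-disubstituted alkene has no geometry to control.

Step 3
Reactants: 7 tetravinyltin
Product: 8 vinyllithium
Conditions: n-BuLi (hexanes), pentane, rt, argon; filter the precipitate, wash with pentane, dissolve in THF, titrate
Reagents that add atoms: n-butyllithium, [Li]CCCC
Why: Tin–lithium exchange (transmetallation) in which the sparingly soluble vinyllithium precipitates from the hydrocarbon, which pulls the exchange forward and should deliver a halide-free reagent after filtration.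

Step 4
Reactants: 3 2-[2-(3,4-dimethoxyphenyl)ethyl]-4,4,5,5-tetramethyl-1,3,2-dioxaborolane; 8 vinyllithium; 6 hept-1-en-2-yl trifluoromethanesulfonate
Product: 10 2-[(3S)-1-(3,4-dimethoxyphenyl)-5-methylidenedecan-3-yl]-4,4,5,5-tetramethyl-1,3,2-dioxaborolane, via lithium vinylboron ate complex 9 (not isolated)
Conditions: 3 + 8 (1.0 equiv), Et2O, 0 °C → rt; evaporate; then 6 (1.1 equiv), Pd(OAc)2 (2 mol%), (Sp,Sp)-MandyPhos [1,1'-bis(bis(4-methoxy-3,5-dimethylphenyl)phosphino)-2,2'-bis((R)-α-(dimethylamino)benzyl)ferrocene] (2.4 mol%), THF, 60 °C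
Reagents that add atoms: none
Why: Vinyllithium adds to boron of 3 to give the four-coordinate ate complex 9; oxidative addition of 6 to zerovalent palladium gives a cationic hept-1-en-2-yl complex of divalent palladium that binds the vinyl π-bond of 9 and triggers a 1,2-metallate shift, in which the arylethyl group moves from boron to the boron-bearing carbon anti to palladium (C2–C3) while palladium takes the terminal carbon, and reductive elimination then joins C4 to C5. The closest known reaction type is the palladium-catalysed enantioselective conjunctive cross-coupling of vinylboron ate complexes with aryl and alkenyl triflates. No ring is closed. The single new stereocentre, C3, is controlled by the chiral ferrocenyl bisphosphine on palladium, which selects the enantioface of the bound vinyl group during the shift. The step needs the metallate shift to outrun direct vinyl transmetallation and β-hydride elimination; the non-coordinating triflate counter-ion, the absence of halide (tin-derived vinyllithium, triflate electrophile) and the wide bite angle of the ligand should secure this. The primary arylethyl carbon is the only carbon group on boron that can migrate, so the site of bond formation is not in doubt.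

Step 5
Reactants: 10 2-[(3S)-1-(3,4-dimethoxyphenyl)-5-methylidenedecan-3-yl]-4,4,5,5-tetramethyl-1,3,2-dioxaborolane
Product: 11 (3S)-1-(3,4-dimethoxyphenyl)-5-methylidenedecan-3-ol
Conditions: 3 M NaOH (aq), 30% H2O2, THF, 0 °C → rt; Na2S2O3 quench
Reagents that add atoms: hydrogen peroxide, OO
Why: Boronate oxidation, in which hydroperoxide adds to boron and C3 migrates from boron to oxygen with retention, so (3S)-10 should give (3S)-11, while the unactivated methylidene and the dimethoxybenzene ring are inert to alkaline peroxide.

Step 6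
Reactants: 11 (3S)-1-(3,4-dimethoxyphenyl)-5-methylidenedecan-3-ol
Product: 13 (3S)-1-(3,4-dimethoxyphenyl)-3-hydroxydecan-5-one, via ozonide 12 (not isolated)
Conditions: O3/O2, CH2Cl2 (no alcohol cosolvent), −78 °C, Sudan Red 7B as end-point indicator; then PPh3 (1.5 equiv), −78 °C → rt
Reagents that add atoms: ozone, [O-][O+]=O
Why: Ozonolysis (Criegee mechanism), in which the 1,1-disubstituted alkene should react with ozone far faster than the dimethoxybenzene ring, the ozonide 12 is reduced by the phosphine to the C5 ketone and formaldehyde, and the cold neutral work-up should spare the β-hydroxy ketone from dehydration; C3 is not touched.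

Step 7
Reactants: 13 (3S)-1-(3,4-dimethoxyphenyl)-3-hydroxydecan-5-one
Product: 15 (3S,5S)-1-(3,4-dimethoxyphenyl)-5-hydroxydecan-3-yl acetate, via samarium-bound acetaldehyde hemiacetal 14 (not isolated)
Conditions: MeCHO (6 equiv, freshly distilled), SmI2 (0.2 equiv, THF solution), THF, −10 °C, dark; aq NaHCO3 quench
Reagents that add atoms: acetaldehyde, CC=O
Why: Evans–Tishchenko reduction, in which the C3 hydroxyl forms a hemiacetal with acetaldehyde on trivalent samarium and the hemiacetal hydride is passed intramolecularly to the C5 ketone through a chair-like six-membered transition state with both oxygen atoms on the metal, which should set C5 anti to C3 (5S), leave the acetyl group on O3 and free the new C5 hydroxyl.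

Compound list
1 | 3,4-dimethoxystyrene (4-ethenyl-1,2-dimethoxybenzene) | COc1ccc(C=C)cc1OC | starting material
2 | pinacolborane (4,4,5,5-tetramethyl-1,3,2-dioxaborolane) | CC1(C)OBOC1(C)C | starting material
3 | 2-[2-(3,4-dimethoxyphenyl)ethyl]-4,4,5,5-tetramethyl-1,3,2-dioxaborolane | COc1ccc(CCB2OC(C)(C)C(C)(C)O2)cc1OC | intermediate
4 | heptan-2-one | CCCCCC(C)=O | starting material
5 | lithium hept-1-en-2-olate | [Li+].[O-]C(=C)CCCCC | intermediate
6 | hept-1-en-2-yl trifluoromethanesulfonate | CCCCCC(=C)OS(=O)(=O)C(F)(F)F | intermediate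
7 | tetravinyltin (tetraethenylstannane) | C=C[Sn](C=C)(C=C)C=C | starting material
8 | vinyllithium (ethenyllithium) | [Li]C=C | intermediate
9 | lithium 2-[2-(3,4-dimethoxyphenyl)ethyl]-2-ethenyl-4,4,5,5-tetramethyl-1,3,2-dioxaborolan-2-uide (ate complex) | [Li+].C=C[B-]1(CCc2ccc(OC)c(OC)c2)OC(C)(C)C(C)(C)O1 | intermediate
10 | 2-[(3S)-1-(3,4-dimethoxyphenyl)-5-methylidenedecan-3-yl]-4,4,5,5-tetramethyl-1,3,2-dioxaborolane | C=C(CCCCC)C[C@H](CCc1ccc(OC)c(OC)c1)B1OC(C)(C)C(C)(C)O1 | intermediate
11 | (3S)-1-(3,4-dimethoxyphenyl)-5-methylidenedecan-3-ol | C=C(CCCCC)C[C@H](CCc1ccc(OC)c(OC)c1)O | intermediate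
12 | (2S)-4-(3,4-dimethoxyphenyl)-1-(3-pentyl-1,2,4-trioxolan-3-yl)butan-2-ol (ozonide; both epimers at the ring carbon) | CCCCCC1(OCOO1)C[C@H](CCc2ccc(OC)c(OC)c2)O | intermediate
13 | (3S)-1-(3,4-dimethoxyphenyl)-3-hydroxydecan-5-one | CCCCCC(=O)C[C@H](CCc1ccc(OC)c(OC)c1)O | intermediate
14 | (3S)-1-(3,4-dimethoxyphenyl)-3-(1-hydroxyethoxy)decan-5-one (hemiacetal; samarium-bound in the flask, drawn in its neutral form) | CCCCCC(=O)C[C@H](CCc1ccc(OC)c(OC)c1)OC(C)O | intermediate
15 | (3S,5S)-1-(3,4-dimethoxyphenyl)-5-hydroxydecan-3-yl acetate | CCCCC[C@H](O)C[C@H](CCc1ccc(OC)c(OC)c1)OC(C)=O | target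

Total step count: 7. Longest linear sequence: 5 steps (steps 1, 4, 5, 6, 7, from 3,4-dimethoxystyrene); steps 2 and 3 are side branches that feed step 4.

Steps most likely to fail

Step 4. What may go wrong: direct transfer of the vinyl group from boron to palladium (Suzuki-type coupling to a 1,3-diene), β-hydride elimination after the shift, or weak enantioface discrimination with this α-branched alkenyl electrophile. The fallback forms the two bonds one after the other and sets the stereocentre by alkene diboration. It sets out from boronate 3 and vinyllithium 8: ate complex 9 is treated with I2 (THF, −78 °C) and then NaOMe/MeOH (Zweifel olefination) to give 4-(3,4-dimethoxyphenyl)but-1-ene F1. Enantioselective diboration (Pt(dba)3, a TADDOL-derived phosphonite of the appropriate handedness, bis(pinacolato)diboron, THF, 60 °C) should give 2,2'-[(2R)-4-(3,4-dimethoxyphenyl)butane-1,2-diyl]bis(4,4,5,5-tetramethyl-1,3,2-dioxaborolane) F2. A Suzuki–Miyaura coupling that engages only the primary C–B bond (triflate 6, Pd(OAc)2, 2-dicyclohexylphosphino-2',6'-diisopropoxybiphenyl, KOH, THF/H2O, 70 °C) then comes back to the route at boronate 10.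

Step 7. What may go wrong: aldol-type self-condensation of the enolisable aldehyde at the samarium centre, which stalls the hydride transfer, or drift of the acetyl group from O3 to O5 in the product. The fallback uses the Tishchenko ester only as a marker for O3 and installs the acetyl group by ordinary acylation. It sets out from ketone 13: the same directed reduction with non-enolisable benzaldehyde (PhCHO, SmI2 cat., THF, −10 °C) should give (3S,5S)-1-(3,4-dimethoxyphenyl)-5-hydroxydecan-3-yl benzoate F3. Silylation (TBSOTf, 2,6-lutidine, CH2Cl2, −78 °C) gives (3S,5S)-5-[(tert-butyldimethylsilyl)oxy]-1-(3,4-dimethoxyphenyl)decan-3-yl benzoate F4. Reductive removal of the benzoate (iBu2AlH, CH2Cl2, −78 °C) gives (3S,5S)-5-[(tert-butyldimethylsilyl)oxy]-1-(3,4-dimethoxyphenyl)decan-3-ol F5. Acetylation (Ac2O, pyridine, 4-dimethylaminopyridine) gives (3S,5S)-5-[(tert-butyldimethylsilyl)oxy]-1-(3,4-dimethoxyphenyl)decan-3-yl acetate F6. Desilylation under non-basic conditions (HF·pyridine, THF, 0 °C) comes back to the route at target 15.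

Step 6. What may go wrong: ozone attack on the electron-rich dimethoxybenzene ring once the alkene is consumed, or dehydration and retro-aldol cleavage of the β-hydroxy ketone during work-up. The fallback is a two-stage glycol cleavage without ozone. It sets out from alcohol 11: dihydroxylation (OsO4 cat., N-methylmorpholine N-oxide, acetone/H2O, rt) gives (4S)-6-(3,4-dimethoxyphenyl)-2-pentylhexane-1,2,4-triol F7, which is isolated. Periodate cleavage of the 1,2-diol (NaIO4, THF/pH 7 buffer, 0 °C) comes back to the route at ketone 13.

Further compounds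
F1 | step 4 | 4-(3,4-dimethoxyphenyl)but-1-ene | C=CCCc1ccc(OC)c(OC)c1
F2 | step 4 | 2,2'-[(2R)-4-(3,4-dimethoxyphenyl)butane-1,2-diyl]bis(4,4,5,5-tetramethyl-1,3,2-dioxaborolane) | CC1(C)OB(C[C@H](CCc2ccc(OC)c(OC)c2)B2OC(C)(C)C(C)(C)O2)OC1(C)C
F3 | step 7 | (3S,5S)-1-(3,4-dimethoxyphenyl)-5-hydroxydecan-3-yl benzoate | CCCCC[C@H](O)C[C@H](CCc1ccc(OC)c(OC)c1)OC(=O)c1ccccc1
F4 | step 7 | (3S,5S)-5-[(tert-butyldimethylsilyl)oxy]-1-(3,4-dimethoxyphenyl)decan-3-yl benzoate | CCCCC[C@H](O[Si](C)(C)C(C)(C)C)C[C@H](CCc1ccc(OC)c(OC)c1)OC(=O)c1ccccc1
F5 | step 7 | (3S,5S)-5-[(tert-butyldimethylsilyl)oxy]-1-(3,4-dimethoxyphenyl)decan-3-ol | CCCCC[C@H](O[Si](C)(C)C(C)(C)C)C[C@H](CCc1ccc(OC)c(OC)c1)O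
F6 | step 7 | (3S,5S)-5-[(tert-butyldimethylsilyl)oxy]-1-(3,4-dimethoxyphenyl)decan-3-yl acetate | CCCCC[C@H](O[Si](C)(C)C(C)(C)C)C[C@H](CCc1ccc(OC)c(OC)c1)OC(C)=O
F7 | step 6 | (4S)-6-(3,4-dimethoxyphenyl)-2-pentylhexane-1,2,4-triol (both epimers at C2) | CCCCCC(O)(CO)C[C@H](CCc1ccc(OC)c(OC)c1)O
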